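**Retrosynthetic overview**
1. 20 ⇐ 19: last step, dearomative 5-exo spiro-hydroalkoxylation of the 3-alkylfuran by the C9 hydroxyl (C13–O bond; both spiro oxygen rings at once).
2. 19 ⇐ 12 + 14: C9–C11 bond by furylethyl-lithium addition to a non-enolisable epoxy ketone; the C6 ketal then becomes the 6-acetate.
3. 12 ⇐ 11: ring A closed by a bridging lactone-enolate alkylation (C3–C4), which fixes C4.
4. 11 ⇐ 5 + 6 + two formaldehyde units: asymmetric Mukaiyama–Michael addition (C4–C5), hydroxymethylation/lactonisation (C10–C20, lactone), methylenation/epoxidation (C17, oxirane).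
5. Ring order: ring B (from 1) → δ-lactone → oxirane → ring A → spiro tetrahydrofuran/dihydrofuran.

Assumption: the SMILES is taken literally, i.e. 4S,5S,6R,8R,9S,10S,13R with H-5 cis to C-20 (rings A/B cis-fused, lactone trans-fused to ring B); labdane numbering (C1–C20) is used for the skeleton from compound 7 onward.

**Route**

Step 1
Reactants: 1 1,4-dioxaspiro[4.5]dec-6-en-8-one
Product: 2 7-iodo-1,4-dioxaspiro[4.5]dec-6-en-8-one
Conditions: I2, pyridine, CH2Cl2, 0 °C→rt
Reagents that add atoms: iodine, II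
Why: Johnson-type α-iodination of an enone (pyridine conjugate addition, iodination, elimination), which leaves the ketal untouched.

Step 2
Reactants: 2 7-iodo-1,4-dioxaspiro[4.5]dec-6-en-8-one; 3 allyl chloride
Product: 5 7-(3-chloropropyl)-1,4-dioxaspiro[4.5]dec-6-en-8-one, via borane 4 (not isolated)
Conditions: 3, 9-BBN, THF, 0 °C→rt; then 2, Pd(dppf)Cl2 (5 mol %), Ph3As, Cs2CO3, DMF–H2O, rt
Reagents that add atoms: none
Why: anti-Markovnikov hydroboration of allyl chloride followed by B-alkyl Suzuki–Miyaura coupling with the α-iodoenone; the primary alkyl chloride is inert to the palladium catalyst under these conditions.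

Step 3
Reactants: 5 7-(3-chloropropyl)-1,4-dioxaspiro[4.5]dec-6-en-8-one; 6 (E)-1-methoxy-1-(trimethylsilyloxy)prop-1-ene
Product: 7 methyl 2-[(6R)-7-(3-chloropropyl)-8-(trimethylsilyloxy)-1,4-dioxaspiro[4.5]dec-7-en-6-yl]propanoate
Conditions: o-tolyl-CBS-oxazaborolidine·HNTf2 (20 mol %; enantiomer chosen for the drawn C5 configuration), Ph3PO (25 mol %), toluene, −20 °C; Et3N, non-aqueous work-up
Reagents that add atoms: none
Why: enantioselective Mukaiyama–Michael addition under metal-free chiral Lewis acid catalysis, in which the oxazaborolidinium ion binds the enone carbonyl and exposes one face of C5, setting C5 (R here) and giving the regiodefined C9=C10 silyl enol ether, while C4 stays an epimer mixture that step 7 erases.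

Step 4
Reactants: 7 methyl 2-[(6R)-7-(3-chloropropyl)-8-(trimethylsilyloxy)-1,4-dioxaspiro[4.5]dec-7-en-6-yl]propanoate
Product: 9 (4aR,8aS)-8a-(3-chloropropyl)-5,5-ethylenedioxy-4-methyloctahydro-1H-isochromene-3,8-dione, via hydroxy ester 8 (not isolated)
Conditions: 37 % aq. HCHO, Sc(OTf)3 (10 mol %), THF, 0 °C→rt; then CSA (10 mol %), toluene, 60 °C
Reagents that add atoms: formaldehyde, C=O
Why: Mukaiyama aldol hydroxymethylation of the silyl enol ether occurs at C10 anti to the C5 side chain, so C20 ends cis to H5 (10S), and acid lactonisation gives the trans-fused δ-lactone, which also blocks retro-aldol loss of formaldehyde.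

Step 5
Reactants: 9 (4aR,8aS)-8a-(3-chloropropyl)-5,5-ethylenedioxy-4-methyloctahydro-1H-isochromene-3,8-dione
Product: 10 (4aR,8aS)-8a-(3-chloropropyl)-5,5-ethylenedioxy-4-methyl-7-methylideneoctahydro-1H-isochromene-3,8-dione
Conditions: (CH2O)n, i-Pr2NH·TFA, THF, reflux
Reagents that add atoms: formaldehyde (from paraformaldehyde), C=O
Why: Mannich-type direct α-methylenation, which can only occur at C8 because C10 is quaternary and the lactone α-position is far less acidic.

Step 6
Reactants: 10 (4aR,8aS)-8a-(3-chloropropyl)-5,5-ethylenedioxy-4-methyl-7-methylideneoctahydro-1H-isochromene-3,8-dione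
Product: 11 (4aR,7R,8aS)-8a-(3-chloropropyl)-5,5-ethylenedioxy-4-methylhexahydrospiro[isochromene-7,2'-oxirane]-3,8-dione
Conditions: t-BuOOH (decane), DBU, CH2Cl2, 0 °C→rt
Reagents that add atoms: tert-butyl hydroperoxide, CC(C)(C)OO
Why: Weitz–Scheffer nucleophilic epoxidation of the enone, in which the enolate closes the oxirane on the β face because the axial C1 methylene on C10 shields the α face of C8, giving 8R (oxirane oxygen cis to C20).

Step 7
Reactants: 11 (4aR,7R,8aS)-8a-(3-chloropropyl)-5,5-ethylenedioxy-4-methylhexahydrospiro[isochromene-7,2'-oxirane]-3,8-dione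
Product: 12 (4S,5S,8R,10S)-6,6-ethylenedioxy-8,17-epoxy-9-oxo-11,12,13,14,15,16-hexanorlabdan-19,20-olide
Conditions: KN(SiMe3)2, n-Bu4NI (10 mol %), THF–DMPU, −78 °C→rt
Reagents that add atoms: none
Why: intramolecular enolate alkylation (6-exo-tet) in which the only acidic C–H is at C4 (the ketone has no α-hydrogen) and the axial chloropropyl arm reaches the lactone enolate only on the face syn to C1, closing ring A as a bicyclo[3.3.1] lactone and forcing C4 to S from either C4 epimer.

Step 8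
Reactants: 13 2-(furan-3-yl)ethanol
Product: 14 3-(2-iodoethyl)furan
Conditions: I2, PPh3, imidazole, CH2Cl2, 0 °C→rt
Reagents that add atoms: iodine, II
Why: Appel-type iodination of a primary alcohol.

Step 9
Reactants: 12 (4S,5S,8R,10S)-6,6-ethylenedioxy-8,17-epoxy-9-oxo-11,12,13,14,15,16-hexanorlabdan-19,20-olide; 14 3-(2-iodoethyl)furan
Product: 16 (4S,5S,8R,9S,10S)-6,6-ethylenedioxy-8,17:15,16-diepoxy-9-hydroxylabda-13(16),14-dien-19,20-olide, via organolithium 15 (not isolated)
Conditions: 14, t-BuLi (2.0 equiv), Et2O, −78 °C; then 12, LaCl3·2LiCl (30 mol %), THF, −78→−30 °C; then H2O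
Reagents that add atoms: none
Why: lithium–iodine exchange then 1,2-addition to the non-enolisable ketone, where equatorial approach is blocked by the two flanking axial carbons (C1 and C17) so the nucleophile enters axially from the β face to give the 9α-hydroxyl (9S), while the bridgehead-flanked lactone and the oxirane survive at low temperature.

Step 10
Reactants: 16 (4S,5S,8R,9S,10S)-6,6-ethylenedioxy-8,17:15,16-diepoxy-9-hydroxylabda-13(16),14-dien-19,20-olide
Product: 17 (4S,5S,8R,9S,10S)-8,17:15,16-diepoxy-9-hydroxy-6-oxolabda-13(16),14-dien-19,20-olide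
Conditions: PPTS (20 mol %), acetone–H2O (10:1), 45 °C
Reagents that add atoms: water, O
Why: mild acid-catalysed ketal hydrolysis that the oxirane, tertiary alcohol and furan tolerate; 17 is reduced at once because C5 is now α to a ketone.

Step 11
Reactants: 17 (4S,5S,8R,9S,10S)-8,17:15,16-diepoxy-9-hydroxy-6-oxolabda-13(16),14-dien-19,20-olide
Product: 18 (4S,5S,6R,8R,9S,10S)-8,17:15,16-diepoxy-6,9-dihydroxylabda-13(16),14-dien-19,20-olide
Conditions: SmI2 (2.5 equiv), MeOH, THF, −78→0 °C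
Reagents that add atoms: none
Why: samarium diiodide ketyl reduction gives the thermodynamic equatorial alcohol (6R, cis to H5), whereas hydride would attack from the open β face and give the axial epimer; lactone, oxirane and furan are inert.

Step 12
Reactants: 18 (4S,5S,6R,8R,9S,10S)-8,17:15,16-diepoxy-6,9-dihydroxylabda-13(16),14-dien-19,20-olide
Product: 19 (4S,5S,6R,8R,9S,10S)-6-acetoxy-8,17:15,16-diepoxy-9-hydroxylabda-13(16),14-dien-19,20-olide
Conditions: Ac2O, DMAP (cat.), pyridine, CH2Cl2, rt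
Reagents that add atoms: acetic anhydride, CC(=O)OC(C)=O
Why: DMAP-catalysed acylation of the secondary alcohol; the hindered tertiary C9 hydroxyl does not react.

Step 13
Reactants: 19 (4S,5S,6R,8R,9S,10S)-6-acetoxy-8,17:15,16-diepoxy-9-hydroxylabda-13(16),14-dien-19,20-olide
Product: 20 (4S,5S,6R,8R,9S,10S,13R)-6-acetoxy-8,17:9,13:15,16-triepoxylabd-14-en-19,20-olide
Conditions: [trans-N,N'-bis(3,5-di-tert-butylsalicylidene)cyclohexane-1,2-diaminato]cobalt (divalent cobalt, 10 mol %; the matched enantiomer, selected for 13R), N-fluoro-2,4,6-trimethylpyridinium triflate (1.3 equiv), PhSiH3 (1.2 equiv), PhCF3, 0 °C; Et3N quench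
Reagents that add atoms: none
Why: Proposed new method: cobalt-hydride hydrogen-atom transfer to the furan α-carbon C16 gives a tertiary, oxygen-stabilised 2H-furanyl radical that is oxidised (radical-polar crossover) to the C13/C15 allyl-oxocarbenium ion, which the C9 hydroxyl captures 5-exo at C13 under buffered, non-equilibrating conditions, so the dearomatised spiro enol ether, which is uphill from the furan, is formed kinetically, with C13 (R) set by the chiral salen ligand together with the substrate; the closest known reaction type is the cobalt-salen/N-fluoropyridinium/silane Markovnikov hydroalkoxylation of unactivated alkenes, which has not been shown on a furan.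

**Compound list**
1 | 1,4-dioxaspiro[4.5]dec-6-en-8-one | O=C1C=CC2(CC1)OCCO2 | starting material
2 | 7-iodo-1,4-dioxaspiro[4.5]dec-6-en-8-one | O=C1CCC2(OCCO2)C=C1I | intermediate
3 | allyl chloride | C=CCCl | starting material
4 | B-(3-chloropropyl)-9-borabicyclo[3.3.1]nonane | ClCCCB1C2CCCC1CCC2 | intermediate
5 | 7-(3-chloropropyl)-1,4-dioxaspiro[4.5]dec-6-en-8-one | O=C1CCC2(OCCO2)C=C1CCCCl | intermediate
6 | (E)-1-methoxy-1-(trimethylsilyloxy)prop-1-ene | C/C=C(/O[Si](C)(C)C)OC | starting material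
7 | methyl 2-[(6R)-7-(3-chloropropyl)-8-(trimethylsilyloxy)-1,4-dioxaspiro[4.5]dec-7-en-6-yl]propanoate (both epimers at the propanoate C2 = C4) | C12(OCCO1)CCC(O[Si](C)(C)C)=C(CCCCl)[C@H]2C(C)C(=O)OC | intermediate
8 | methyl 2-[(6R,7S)-7-(3-chloropropyl)-7-(hydroxymethyl)-8-oxo-1,4-dioxaspiro[4.5]decan-6-yl]propanoate (C4 epimers) | C12(OCCO1)CCC(=O)[C@@](CO)(CCCCl)[C@H]2C(C)C(=O)OC | intermediate
9 | (4aR,8aS)-8a-(3-chloropropyl)-5,5-ethylenedioxy-4-methyloctahydro-1H-isochromene-3,8-dione (trans-fused keto lactone; labdane 5R,10S; C4 epimers) | C12(OCCO1)CCC(=O)[C@]3(CCCCl)COC(=O)C(C)[C@@H]23 | intermediate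
10 | (4aR,8aS)-8a-(3-chloropropyl)-5,5-ethylenedioxy-4-methyl-7-methylideneoctahydro-1H-isochromene-3,8-dione (C4 epimers) | C12(OCCO1)CC(=C)C(=O)[C@]3(CCCCl)COC(=O)C(C)[C@@H]23 | intermediate
11 | (4aR,7R,8aS)-8a-(3-chloropropyl)-5,5-ethylenedioxy-4-methylhexahydrospiro[isochromene-7,2'-oxirane]-3,8-dione (labdane 5R,8R,10S; C4 epimers) | C12(OCCO1)C[C@@]3(CO3)C(=O)[C@]3(CCCCl)COC(=O)C(C)[C@@H]23 | intermediate
12 | (4S,5S,8R,10S)-6,6-ethylenedioxy-8,17-epoxy-9-oxo-11,12,13,14,15,16-hexanorlabdan-19,20-olide | C12(OCCO1)C[C@@]3(CO3)C(=O)[C@]34CCC[C@](C)(C(=O)OC3)[C@@H]24 | intermediate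
13 | 2-(furan-3-yl)ethanol | OCCc1ccoc1 | starting material
14 | 3-(2-iodoethyl)furan | ICCc1ccoc1 | intermediate
15 | 2-(furan-3-yl)ethyllithium | [Li]CCc1ccoc1 | intermediate
16 | (4S,5S,8R,9S,10S)-6,6-ethylenedioxy-8,17:15,16-diepoxy-9-hydroxylabda-13(16),14-dien-19,20-olide | C12(OCCO1)C[C@@]3(CO3)[C@](O)(CCc3ccoc3)[C@]34CCC[C@](C)(C(=O)OC3)[C@@H]24 | intermediate
17 | (4S,5S,8R,9S,10S)-8,17:15,16-diepoxy-9-hydroxy-6-oxolabda-13(16),14-dien-19,20-olide | O=C1C[C@@]2(CO2)[C@](O)(CCc2ccoc2)[C@]23CCC[C@](C)(C(=O)OC2)[C@@H]13 | intermediate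
18 | (4S,5S,6R,8R,9S,10S)-8,17:15,16-diepoxy-6,9-dihydroxylabda-13(16),14-dien-19,20-olide | O[C@@H]1C[C@@]2(CO2)[C@](O)(CCc2ccoc2)[C@]23CCC[C@](C)(C(=O)OC2)[C@@H]13 | intermediate
19 | (4S,5S,6R,8R,9S,10S)-6-acetoxy-8,17:15,16-diepoxy-9-hydroxylabda-13(16),14-dien-19,20-olide | CC(=O)O[C@@H]1C[C@@]2(CO2)[C@](O)(CCc2ccoc2)[C@]23CCC[C@](C)(C(=O)OC2)[C@@H]13 | intermediate
20 | (4S,5S,6R,8R,9S,10S,13R)-6-acetoxy-8,17:9,13:15,16-triepoxylabd-14-en-19,20-olide | CC(=O)O[C@@H]1C[C@@]2(CO2)[C@]2(CC[C@]3(C=COC3)O2)[C@]23CCC[C@](C)(C(=O)OC2)[C@@H]13 | target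

**Step count and risks**

Total step count: 13. Longest linear sequence: 12 (1→2→5→7→9→10→11→12→16→17→18→19→20); step 8 is a one-step branch.

Steps most likely to fail:

Step 13 (the proposed new step). The furan may resist hydrogen-atom transfer, hydrogen may add at C15 instead of C16, the product enol ether may re-enter the cycle, or the acid formed may return 20 to 19. The fallback uses known reactions, sets out from 18 and comes back at 20. Photooxygenation of the furan (O2, rose bengal, hν, i-Pr2NEt, CH2Cl2, −78 °C) gives the γ-hydroxybutenolide (4S,5S,6R,8R,9S,10S)-8,17-epoxy-6,9,16-trihydroxylabd-13-ene-15,16:19,20-diolide F6. NaBH4 in MeOH at 0 °C reduces it to the butenolide (4S,5S,6R,8R,9S,10S)-8,17-epoxy-6,9-dihydroxylabd-13-ene-15,16:19,20-diolide F7. DBU in CH2Cl2 closes the spiro ether by intramolecular oxa-Michael addition of the C9 hydroxyl, giving (4S,5S,6R,8R,9S,10S,13R)-8,17:9,13-diepoxy-6-hydroxylabdane-15,16:19,20-diolide F8 (the reaction equilibrates, and the 13R epimer is separated). i-Bu2AlH (3 equiv, CH2Cl2, −78 °C) reduces the unhindered γ-lactone, far faster than the bridged δ-lactone, to the lactol (4S,5S,6R,8R,9S,10S,13R)-8,17:9,13:15,16-triepoxy-6,15-dihydroxylabdan-19,20-olide F9. Ac2O/pyridine/DMAP gives the diacetate (4S,5S,6R,8R,9S,10S,13R)-6,15-diacetoxy-8,17:9,13:15,16-triepoxylabdan-19,20-olide F10. Me3SiOTf and i-Pr2NEt (CH2Cl2, −78→0 °C) then ionise the anomeric acetate and remove H-14 to give the enol ether 20.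

Step 3. The enone is 2-alkylated and its β-carbon is neopentyl, so conversion or enantioselectivity may be poor, and silyl cations may attack the ketal. The fallback sets out from 5 and comes back at 9. It gives up catalyst control: the Mukaiyama–Michael addition of 6 to 5 is run with an achiral silyl Lewis acid (Me3SiNTf2, 2 mol %, CH2Cl2, −78 °C), a known reaction on hindered enones. This gives 7 together with its enantiomer methyl 2-[(6S)-7-(3-chloropropyl)-8-(trimethylsilyloxy)-1,4-dioxaspiro[4.5]dec-7-en-6-yl]propanoate F1. The mixture is taken through the conditions of step 4, via 8 and its enantiomer methyl 2-[(6S,7R)-7-(3-chloropropyl)-7-(hydroxymethyl)-8-oxo-1,4-dioxaspiro[4.5]decan-6-yl]propanoate F2, to racemic lactone. Preparative chiral SFC removes (4aS,8aR)-8a-(3-chloropropyl)-5,5-ethylenedioxy-4-methyloctahydro-1H-isochromene-3,8-dione F3 and returns 9.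

Step 9. The ketone sits between two fully substituted carbons, and the lactone and oxirane are competing electrophiles. The fallback sets out from 12 and comes back at 16. It uses a small linear sp nucleophile and then saturates it: 3-ethynylfuran and n-BuLi (THF, −78 °C) give lithium (furan-3-yl)acetylide F4, which adds to 12 from the same axial face to give the propargylic alcohol (4S,5S,8R,9S,10S)-6,6-ethylenedioxy-8,17:15,16-diepoxy-9-hydroxylabda-13(16),14-dien-11-yn-19,20-olide F5. Diimide (2-nitrobenzenesulfonylhydrazide, Et3N, CH2Cl2, rt) reduces the triple bond without touching the furan or the oxirane and gives 16.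

Further compounds
F1 | step 3 | methyl 2-[(6S)-7-(3-chloropropyl)-8-(trimethylsilyloxy)-1,4-dioxaspiro[4.5]dec-7-en-6-yl]propanoate (ent-7) | C12(OCCO1)CCC(O[Si](C)(C)C)=C(CCCCl)[C@@H]2C(C)C(=O)OC
F2 | step 3 | methyl 2-[(6S,7R)-7-(3-chloropropyl)-7-(hydroxymethyl)-8-oxo-1,4-dioxaspiro[4.5]decan-6-yl]propanoate (ent-8) | C12(OCCO1)CCC(=O)[C@](CO)(CCCCl)[C@@H]2C(C)C(=O)OC
F3 | step 3 | (4aS,8aR)-8a-(3-chloropropyl)-5,5-ethylenedioxy-4-methyloctahydro-1H-isochromene-3,8-dione (ent-9) | C12(OCCO1)CCC(=O)[C@@]3(CCCCl)COC(=O)C(C)[C@H]23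
F4 | step 9 | lithium (furan-3-yl)acetylide | [Li]C#Cc1ccoc1
F5 | step 9 | (4S,5S,8R,9S,10S)-6,6-ethylenedioxy-8,17:15,16-diepoxy-9-hydroxylabda-13(16),14-dien-11-yn-19,20-olide | C12(OCCO1)C[C@@]3(CO3)[C@](O)(C#Cc3ccoc3)[C@]34CCC[C@](C)(C(=O)OC3)[C@@H]24
F6 | step 13 | (4S,5S,6R,8R,9S,10S)-8,17-epoxy-6,9,16-trihydroxylabd-13-ene-15,16:19,20-diolide (C16 epimers) | O[C@@H]1C[C@@]2(CO2)[C@](O)(CCC2=CC(=O)OC2O)[C@]23CCC[C@](C)(C(=O)OC2)[C@@H]13
F7 | step 13 | (4S,5S,6R,8R,9S,10S)-8,17-epoxy-6,9-dihydroxylabd-13-ene-15,16:19,20-diolide | O[C@@H]1C[C@@]2(CO2)[C@](O)(CCC2=CC(=O)OC2)[C@]23CCC[C@](C)(C(=O)OC2)[C@@H]13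
F8 | step 13 | (4S,5S,6R,8R,9S,10S,13R)-8,17:9,13-diepoxy-6-hydroxylabdane-15,16:19,20-diolide | O[C@@H]1C[C@@]2(CO2)[C@]2(CC[C@]3(CC(=O)OC3)O2)[C@]23CCC[C@](C)(C(=O)OC2)[C@@H]13
F9 | step 13 | (4S,5S,6R,8R,9S,10S,13R)-8,17:9,13:15,16-triepoxy-6,15-dihydroxylabdan-19,20-olide (C15 epimers) | O[C@@H]1C[C@@]2(CO2)[C@]2(CC[C@]3(CC(O)OC3)O2)[C@]23CCC[C@](C)(C(=O)OC2)[C@@H]13
F10 | step 13 | (4S,5S,6R,8R,9S,10S,13R)-6,15-diacetoxy-8,17:9,13:15,16-triepoxylabdan-19,20-olide (C15 epimers) | CC(=O)O[C@@H]1C[C@@]2(CO2)[C@]2(CC[C@]3(CC(OC(C)=O)OC3)O2)[C@]23CCC[C@](C)(C(=O)OC2)[C@@H]13
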